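**Retrosynthetic overview**
1. Last bond made (key step): the ester C–O bond between the carboxyl group of the diketo acid and the terminal CH2 of (S)-glycidyl acetate. Epoxide opening gives the acyl–O–CH2 link, the free secondary OH and the (2R) glycerol centre in one operation, with no protecting group on the glycerol part.
2. The diketo acid comes from its tert-butyl ester / dioxolane. Its ring methyl and masked 3-oxobutyl arm come from a one-pot asymmetric conjugate addition / enolate methylation on a 1-acyl-3,3-dimethylcyclohexene, which sets both ring stereocentres.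
3. The enone comes from 3,3-dimethylcyclohexenyl triflate (from 3-methylcyclohex-2-en-1-one) and the aldehyde from ozonolysis of tert-butyl (R)-citronellate, which carries the (3R) methyl centre.
4. Rings: the only carbocycle is bought in 3-methylcyclohex-2-en-1-one and carried through; no ring is formed in the route.

Target as read from the SMILES: ring (1R,2S), with the ring methyl trans to the 3-oxobutyl arm and the acyl group cis to it; chain (3R); glycerol (2R).

The facial sense of the new copper catalyst in step 6 cannot be known in advance; the ligand enantiomer that gives the (2S) adduct is used.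

**Step 1**
Reactants: 1 3-methylcyclohex-2-en-1-one
Product: 3 3,3-dimethylcyclohex-1-en-1-yl trifluoromethanesulfonate, via bromomagnesium enolate 2 (not isolated)
Conditions: MeMgBr (1.2 equiv), CuBr·SMe2 (5 mol %), THF, −30 °C; then PhNTf2 (1.3 equiv), DMPU, −30 °C → rt
Reagents that add atoms: methylmagnesium bromide C[Mg]Br; N-phenylbis(trifluoromethanesulfonimide) O=S(=O)(N(c1ccccc1)S(=O)(=O)C(F)(F)F)C(F)(F)F
Why: Copper-catalysed 1,4-addition of the methyl Grignard reagent gives the enolate regiospecifically on the side of the new quaternary carbon, and O-triflation (enolate trapping) fixes the double bond there; no stereocentre is formed.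

**Step 2**
Reactants: 4 (R)-citronellic acid
Product: 5 tert-butyl (3R)-3,7-dimethyloct-6-enoate
Conditions: t-BuOC(=NH)CCl3 (2 equiv), BF3·OEt2 (2 mol %), CH2Cl2/cyclohexane, 0 °C → rt
Reagents that add atoms: tert-butyl 2,2,2-trichloroacetimidate CC(C)(C)OC(=N)C(Cl)(Cl)Cl
Why: Acid-catalysed tert-butyl transfer from the trichloroacetimidate (tert-butyl esterification) is mild enough to leave the trisubstituted alkene and the (3R) centre untouched.

**Step 3**
Reactants: 5 tert-butyl (3R)-3,7-dimethyloct-6-enoate
Product: 7 tert-butyl (3R)-3-methyl-6-oxohexanoate, via ozonide 6 (not isolated)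
Conditions: O3, CH2Cl2, −78 °C; then PPh3, −78 °C → rt
Reagents that add atoms: ozone [O-][O+]=O
Why: Ozonolysis with reductive work-up (Criegee mechanism) cleaves the only C=C bond to the aldehyde, and the (3R) centre is remote from it and not enolisable.

**Step 4**
Reactants: 3 3,3-dimethylcyclohex-1-en-1-yl trifluoromethanesulfonate; 7 tert-butyl (3R)-3-methyl-6-oxohexanoate
Product: 8 tert-butyl (3R)-6-(3,3-dimethylcyclohex-1-en-1-yl)-6-hydroxy-3-methylhexanoate (both C6 epimers)
Conditions: CrCl2 (4 equiv), NiCl2 (2 mol %), DMF, rt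
Reagents that add atoms: none
Why: Nozaki–Hiyama–Kishi coupling: nickel-catalysed activation of the C–OTf bond and transmetalation to chromium give an alkenylchromium reagent that adds to the aldehyde in the presence of the ester; the new carbinol centre is removed in step 5.

**Step 5**
Reactants: 8 tert-butyl (3R)-6-(3,3-dimethylcyclohex-1-en-1-yl)-6-hydroxy-3-methylhexanoate
Product: 9 tert-butyl (3R)-6-(3,3-dimethylcyclohex-1-en-1-yl)-3-methyl-6-oxohexanoate
Conditions: Dess–Martin periodinane (1.3 equiv), CH2Cl2, 0 °C → rt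
Reagents that add atoms: none
Why: Dess–Martin oxidation of the secondary allylic alcohol gives the conjugated enone without moving the double bond or touching the ester.

**Step 6**
Reactants: 9 tert-butyl (3R)-6-(3,3-dimethylcyclohex-1-en-1-yl)-3-methyl-6-oxohexanoate; 10 2-(2-bromoethyl)-2-methyl-1,3-dioxolane
Product: 13 tert-butyl (3R)-3-methyl-6-[(1R,2S)-1,3,3-trimethyl-2-[2-(2-methyl-1,3-dioxolan-2-yl)ethyl]cyclohexyl]-6-oxohexanoate, via Grignard reagent 11 (not isolated), via magnesium enolate 12 (not isolated)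
Conditions: 10, Mg, THF, 30 °C (gives 11, 1.5 equiv); 9, CuBr·SMe2 (5 mol %), 1-[2-(diphenylphosphino)ferrocenyl]ethyldicyclohexylphosphine (Josiphos, 6 mol %, enantiomer giving the (2S) adduct), t-BuOMe, −78 °C, slow addition of 11; then MeI (5 equiv), DMPU (5 equiv), −78 → 0 °C
Reagents that add atoms: iodomethane CI
Why: Proposed new method: an enantioselective copper-catalysed 1,4-addition of a functionalised primary alkyl Grignard reagent to a 1-acylcyclohexene whose β-carbon is flanked by a quaternary carbon, with C-methylation of the resulting tetrasubstituted magnesium enolate in the same flask, has not been shown; the ferrocenyl diphosphine–CuBr complex is transmetalated by 11 to a chiral alkylcopper species that binds the enone C=C as a π-complex, adds at the β-carbon (ring C2) to give a σ-bonded trivalent copper enolate and reductively eliminates, so the ligand chooses the alkene face (catalyst control, 2S); the enolate is formed only toward ring C1, and MeI then attacks the face away from the new C2 side chain, which in the conformer with that chain equatorial is also the face not shielded by the axial C3 methyl, so the methyl enters trans to the side chain and the acyl group ends up cis to it (1R); closest known reaction type: CuBr·SMe2/ferrocenyl-diphosphine-catalysed conjugate addition of Grignard reagents to acyclic enones, with alkylative trapping of the magnesium enolate.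

**Step 7**
Reactants: 13 tert-butyl (3R)-3-methyl-6-[(1R,2S)-1,3,3-trimethyl-2-[2-(2-methyl-1,3-dioxolan-2-yl)ethyl]cyclohexyl]-6-oxohexanoate
Product: 14 (3R)-3-methyl-6-oxo-6-[(1R,2S)-1,3,3-trimethyl-2-(3-oxobutyl)cyclohexyl]hexanoic acid
Conditions: TFA/CH2Cl2/H2O (10:10:1), 0 °C → rt
Reagents that add atoms: water O
Why: Acidolysis cleaves the tert-butyl ester through the tert-butyl cation and aqueous acid hydrolyses the dioxolane; ring C1 is quaternary, ring C2 is not α to a carbonyl and the (3R) centre is β to the carboxyl group, so nothing can epimerise.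

**Step 8**
Reactants: 15 (R)-glycidol
Product: 16 (S)-glycidyl acetate
Conditions: Ac2O (1.1 equiv), Et3N (1.2 equiv), DMAP (2 mol %), CH2Cl2, 0 °C
Reagents that add atoms: acetic anhydride CC(=O)OC(C)=O
Why: DMAP-catalysed acetylation of the primary alcohol does not touch the stereocentre; the descriptor changes from R to S only through the priority rules.

**Step 9**
Reactants: 14 (3R)-3-methyl-6-oxo-6-[(1R,2S)-1,3,3-trimethyl-2-(3-oxobutyl)cyclohexyl]hexanoic acid; 16 (S)-glycidyl acetate
Product: 17 [(2R)-3-(acetyloxy)-2-hydroxypropyl] (3R)-3-methyl-6-oxo-6-[(1R,2S)-1,3,3-trimethyl-2-(3-oxobutyl)cyclohexyl]hexanoate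
Conditions: 16 (1.5 equiv), (R,R)-N,N′-bis(3,5-di-tert-butylsalicylidene)-1,2-cyclohexanediaminocobalt (C36H52CoN2O2, 5 mol %, oxidised in the flask by air and 14 to the trivalent cobalt carboxylate), i-Pr2NEt (0.5 equiv), t-BuOMe, 0 °C → rt
Reagents that add atoms: none
Why: Carboxylate opening of the terminal epoxide at its unsubstituted carbon (SN2, one trivalent cobalt salen centre activating the epoxide and a second delivering the carboxylate) forms the ester C–O bond and frees the secondary hydroxyl; the epoxide stereocentre is not touched and becomes the (2R) glycerol centre.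

**Compound list**
1 | 3-methylcyclohex-2-en-1-one | CC1=CC(=O)CCC1 | starting material
2 | bromomagnesium 3,3-dimethylcyclohex-1-en-1-olate | CC1(C)CCCC(O[Mg]Br)=C1 | intermediate
3 | 3,3-dimethylcyclohex-1-en-1-yl trifluoromethanesulfonate | CC1(C)CCCC(OS(=O)(=O)C(F)(F)F)=C1 | intermediate
4 | (R)-citronellic acid, (3R)-3,7-dimethyloct-6-enoic acid | C[C@H](CCC=C(C)C)CC(=O)O | starting material
5 | tert-butyl (3R)-3,7-dimethyloct-6-enoate | C[C@H](CCC=C(C)C)CC(=O)OC(C)(C)C | intermediate
6 | tert-butyl (3R)-5-(5,5-dimethyl-1,2,4-trioxolan-3-yl)-3-methylpentanoate (ozonide, both epimers at the trioxolane carbon) | C[C@H](CCC1OOC(C)(C)O1)CC(=O)OC(C)(C)C | intermediate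
7 | tert-butyl (3R)-3-methyl-6-oxohexanoate | C[C@H](CCC=O)CC(=O)OC(C)(C)C | intermediate
8 | tert-butyl (3R)-6-(3,3-dimethylcyclohex-1-en-1-yl)-6-hydroxy-3-methylhexanoate (both C6 epimers) | C[C@H](CCC(O)C1=CC(C)(C)CCC1)CC(=O)OC(C)(C)C | intermediate
9 | tert-butyl (3R)-6-(3,3-dimethylcyclohex-1-en-1-yl)-3-methyl-6-oxohexanoate | C[C@H](CCC(=O)C1=CC(C)(C)CCC1)CC(=O)OC(C)(C)C | intermediate
10 | 2-(2-bromoethyl)-2-methyl-1,3-dioxolane | CC1(CCBr)OCCO1 | starting material
11 | [2-(2-methyl-1,3-dioxolan-2-yl)ethyl]magnesium bromide | CC1(CC[Mg]Br)OCCO1 | intermediate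
12 | tert-butyl (3R)-6-(bromomagnesiooxy)-6-[(2S)-3,3-dimethyl-2-[2-(2-methyl-1,3-dioxolan-2-yl)ethyl]cyclohexylidene]-3-methylhexanoate (magnesium enolate, enolate geometry not defined) | CC1(CC[C@H]2C(C)(C)CCCC2=C(O[Mg]Br)CC[C@@H](C)CC(=O)OC(C)(C)C)OCCO1 | intermediate
13 | tert-butyl (3R)-3-methyl-6-[(1R,2S)-1,3,3-trimethyl-2-[2-(2-methyl-1,3-dioxolan-2-yl)ethyl]cyclohexyl]-6-oxohexanoate | CC1(CC[C@H]2C(C)(C)CCC[C@@]2(C)C(=O)CC[C@@H](C)CC(=O)OC(C)(C)C)OCCO1 | intermediate
14 | (3R)-3-methyl-6-oxo-6-[(1R,2S)-1,3,3-trimethyl-2-(3-oxobutyl)cyclohexyl]hexanoic acid | CC(=O)CC[C@H]1C(C)(C)CCC[C@@]1(C)C(=O)CC[C@@H](C)CC(=O)O | intermediate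
15 | (R)-glycidol, [(2R)-oxiran-2-yl]methanol | OC[C@@H]1CO1 | starting material
16 | (S)-glycidyl acetate, [(2S)-oxiran-2-yl]methyl acetate | CC(=O)OC[C@@H]1CO1 | intermediate
17 | [(2R)-3-(acetyloxy)-2-hydroxypropyl] (3R)-3-methyl-6-oxo-6-[(1R,2S)-1,3,3-trimethyl-2-(3-oxobutyl)cyclohexyl]hexanoate | CC(=O)CC[C@H]1C(C)(C)CCC[C@@]1(C)C(=O)CC[C@@H](C)CC(=O)OC[C@H](O)COC(C)=O | target

**Step count**
Total: 9 steps. Longest linear sequence: 7 steps (steps 2, 3, 4, 5, 6, 7 and 9, from 4 to 17).

**Three steps most likely to fail**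

Step 6 (the proposed new method). The β-carbon is neopentyl-like and the enone is α-substituted, so conversion or enantioselectivity may be low, and the methylation may be sluggish or less face-selective than expected. Fallback with known chemistry: setting out from 9, catalyst control is given up. Grignard reagent 11 is added under achiral copper catalysis (CuBr·SMe2, 10 mol %, no ligand) with Me3SiCl in THF at −78 °C, and the adduct is isolated as the silyl enol ether tert-butyl (3R)-6-[3,3-dimethyl-2-[2-(2-methyl-1,3-dioxolan-2-yl)ethyl]cyclohexylidene]-3-methyl-6-(trimethylsilyloxy)hexanoate F1. Both ring epimers form, about 1:1, because the (3R) centre is too remote to bias the addition. Benzyltrimethylammonium fluoride in THF then gives the regiodefined benzyltrimethylammonium (4R)-6-tert-butoxy-1-[3,3-dimethyl-2-[2-(2-methyl-1,3-dioxolan-2-yl)ethyl]cyclohexylidene]-4-methyl-6-oxohexan-1-olate F2, which MeI methylates at the ring carbon anti to the side chain. The product is 13 together with its ring diastereomer tert-butyl (3R)-3-methyl-6-[(1S,2R)-1,3,3-trimethyl-2-[2-(2-methyl-1,3-dioxolan-2-yl)ethyl]cyclohexyl]-6-oxohexanoate F3. The two are diastereomers and are separated by preparative HPLC; the route continues from 13.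

Step 7. The cis-disposed 1,6-diketone may undergo acid-promoted intramolecular aldol condensation while the tert-butyl ester is cleaved. Fallback: setting out from 9, the side-chain ketone is carried as a terminal alkene instead of a ketal, so the 1,6-diketone never meets strong acid. Step 6 is run with commercial but-3-en-1-ylmagnesium bromide in place of 11 and gives, through the magnesium enolate tert-butyl (3R)-6-(bromomagnesiooxy)-6-[(2S)-2-(but-3-en-1-yl)-3,3-dimethylcyclohexylidene]-3-methylhexanoate F4 and MeI, the alkenyl ketone tert-butyl (3R)-6-[(1R,2S)-2-(but-3-en-1-yl)-1,3,3-trimethylcyclohexyl]-3-methyl-6-oxohexanoate F5. Anhydrous TFA/CH2Cl2 cleaves only the tert-butyl ester to (3R)-6-[(1R,2S)-2-(but-3-en-1-yl)-1,3,3-trimethylcyclohexyl]-3-methyl-6-oxohexanoic acid F6. A Tsuji–Wacker oxidation (PdCl2 10 mol %, CuCl, O2, DMF/H2O, rt) then turns the terminal alkene into the methyl ketone under nearly neutral conditions and returns to 14. This fallback still uses the step 6 reaction; if that fails as well, the same alkene variant is run through the stepwise sequence of the first fallback.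

Step 9. Attack at the internal epoxide carbon, or acyl migration between the primary and secondary oxygens during reaction or chromatography, would give regioisomeric diacylglycerols. Fallback: setting out from 14, the ester C–O bond is made by acyl substitution instead of epoxide opening. Steglich esterification (EDC·HCl, DMAP, CH2Cl2) with commercial (S)-solketal gives the acetonide ester [(4R)-2,2-dimethyl-1,3-dioxolan-4-yl]methyl (3R)-3-methyl-6-oxo-6-[(1R,2S)-1,3,3-trimethyl-2-(3-oxobutyl)cyclohexyl]hexanoate F7. Me2BBr in CH2Cl2 at −50 °C removes the acetonide without acyl migration and gives the monoacylglycerol (2R)-2,3-dihydroxypropyl (3R)-3-methyl-6-oxo-6-[(1R,2S)-1,3,3-trimethyl-2-(3-oxobutyl)cyclohexyl]hexanoate F8. Acetylation of the primary hydroxyl alone (AcCl, 2,4,6-collidine, CH2Cl2, −78 °C) gives 17.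

**Further compounds**
F1 | step 6 | tert-butyl (3R)-6-[3,3-dimethyl-2-[2-(2-methyl-1,3-dioxolan-2-yl)ethyl]cyclohexylidene]-3-methyl-6-(trimethylsilyloxy)hexanoate (both ring epimers) | CC1(CCC2C(C)(C)CCCC2=C(O[Si](C)(C)C)CC[C@@H](C)CC(=O)OC(C)(C)C)OCCO1
F2 | step 6 | benzyltrimethylammonium (4R)-6-tert-butoxy-1-[3,3-dimethyl-2-[2-(2-methyl-1,3-dioxolan-2-yl)ethyl]cyclohexylidene]-4-methyl-6-oxohexan-1-olate | C[N+](C)(C)Cc1ccccc1.[O-]C(CC[C@@H](C)CC(=O)OC(C)(C)C)=C1CCCC(C)(C)C1CCC1(C)OCCO1
F3 | step 6 | tert-butyl (3R)-3-methyl-6-[(1S,2R)-1,3,3-trimethyl-2-[2-(2-methyl-1,3-dioxolan-2-yl)ethyl]cyclohexyl]-6-oxohexanoate | CC1(CC[C@@H]2C(C)(C)CCC[C@]2(C)C(=O)CC[C@@H](C)CC(=O)OC(C)(C)C)OCCO1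
F4 | step 7 | tert-butyl (3R)-6-(bromomagnesiooxy)-6-[(2S)-2-(but-3-en-1-yl)-3,3-dimethylcyclohexylidene]-3-methylhexanoate | C=CCC[C@H]1C(C)(C)CCCC1=C(O[Mg]Br)CC[C@@H](C)CC(=O)OC(C)(C)C
F5 | step 7 | tert-butyl (3R)-6-[(1R,2S)-2-(but-3-en-1-yl)-1,3,3-trimethylcyclohexyl]-3-methyl-6-oxohexanoate | C=CCC[C@H]1C(C)(C)CCC[C@@]1(C)C(=O)CC[C@@H](C)CC(=O)OC(C)(C)C
F6 | step 7 | (3R)-6-[(1R,2S)-2-(but-3-en-1-yl)-1,3,3-trimethylcyclohexyl]-3-methyl-6-oxohexanoic acid | C=CCC[C@H]1C(C)(C)CCC[C@@]1(C)C(=O)CC[C@@H](C)CC(=O)O
F7 | step 9 | [(4R)-2,2-dimethyl-1,3-dioxolan-4-yl]methyl (3R)-3-methyl-6-oxo-6-[(1R,2S)-1,3,3-trimethyl-2-(3-oxobutyl)cyclohexyl]hexanoate | CC(=O)CC[C@H]1C(C)(C)CCC[C@@]1(C)C(=O)CC[C@@H](C)CC(=O)OC[C@H]2COC(C)(C)O2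
F8 | step 9 | (2R)-2,3-dihydroxypropyl (3R)-3-methyl-6-oxo-6-[(1R,2S)-1,3,3-trimethyl-2-(3-oxobutyl)cyclohexyl]hexanoate | CC(=O)CC[C@H]1C(C)(C)CCC[C@@]1(C)C(=O)CC[C@@H](C)CC(=O)OC[C@H](O)CO
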